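The dimer is cut at ring C into natural 8-epi-xanthatin (diene) and its antipodal dihydro congener 22 (dienophile); an exo Diels–Alder union and γ-hydroxylation at C1 finish the target. Everything rests on the cycloheptene ring D of 22: its edge C8′(O–CH)–C9′(CH2) is flanked by the all-cis centres C7′ (CH on the lactone), C8′ and C10′ (CH–CH3), the imprint of an endo [4+2] adduct. The key step, a catalytic asymmetric Diels–Alder reaction of the acyclic 2-silyloxy diene 4 with methyl vinyl ketone, forms C7′–C8′ and C9′–C10′ and all three centres at once in a cyclohexene; one-carbon insertion (C5′) through its enol ether then gives the cycloheptene.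

Key step: step 3

Remark on locants: xanthanolide numbering is used. Unprimed carbons belong to the hydroxylated unit (lactone ring A, cycloheptane ring B), ring C is the cyclohexene made in step 14, and primed carbons belong to the spiro-lactone unit (cycloheptene ring D = C1′, C5′–C10′; lactone ring E = C7′, C8′, O, C12′, C11′).

Assumption: 8-epi-xanthatin (23), the natural (3aR,7S,8aR) lactone, is bought as an isolated natural product; the spiro-lactone unit of the target has the mirror-image configuration at C7′, C8′ and C10′ and is therefore made by synthesis.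

Step 1
Reactants: 1 pent-1-en-3-one; 2 but-3-en-1-yl acetate
Product: 3 (3E)-5-oxohept-3-en-1-yl acetate
Conditions: second-generation Grubbs catalyst (H2IMes)(PCy3)Cl2Ru=CHPh (3 mol %), 1 (3 equiv), CH2Cl2, 40 °C
Reagents that add atoms: none
Why: Olefin cross-metathesis of a terminal alkene with an electron-poor vinyl ketone favours the cross product and should give the E-enone under thermodynamic control.

Step 2
Reactants: 3 (3E)-5-oxohept-3-en-1-yl acetate
Product: 4 (3E,5Z)-5-(triisopropylsilyloxy)hepta-3,5-dien-1-yl acetate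
Conditions: i-Pr3SiOTf, Et3N, CH2Cl2, −78 → 0 °C
Reagents that add atoms: triisopropylsilyl trifluoromethanesulfonate, CC(C)[Si](C(C)C)(C(C)C)OS(=O)(=O)C(F)(F)F
Why: Soft enolisation (silyl triflate/amine) should remove an α′-proton of the ethyl ketone and give the cross-conjugated 2-silyloxy diene, with the Z enol ether (methyl cis to oxygen) expected as for ethyl ketones.

Step 3
Reactants: 4 (3E,5Z)-5-(triisopropylsilyloxy)hepta-3,5-dien-1-yl acetate; 5 but-3-en-2-one
Product: 6 2-[(1R,4R,6S)-6-acetyl-4-methyl-3-(triisopropylsilyloxy)cyclohex-2-en-1-yl]ethyl acetate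
Conditions: (R)-o-tolyl-CBS oxazaborolidine (20 mol %), Tf2NH (17 mol %), CH2Cl2, −78 → −40 °C
Reagents that add atoms: none
Why: The oxazaborolidinium ion formed from the oxazaborolidine and Tf2NH binds the carbonyl of 5 and lowers its LUMO, and the silyloxy diene then adds in a concerted but asynchronous [4+2] cycloaddition in which the nucleophilic terminus C10′ bonds to the β-carbon (future C9′) slightly ahead of C7′–C8′. The closest known reaction type is the oxazaborolidinium-catalysed Diels–Alder reaction of 2-silyloxy-1,3-dienes with acrylates and enones. The cyclohexene (C7′, C8′, C9′, C10′, C1′, C6′) closes as a thermally allowed suprafacial [4π+2π] cycloaddition through an endo, boat-like transition state. C8′ is set by the catalyst, whose (R) form is expected, by analogy with its adducts of acrylates and simple dienes, to expose the enone face that leads to the 6S adduct; C7′ and C10′ follow from the endo rule and from the diene geometry (3E side chain and 5Z methyl both in outside positions), which puts acetyl, side chain and methyl all cis. The step needs para regiochemistry, secured by the silyloxy group that makes C10′ the nucleophilic terminus and overrides the two terminal alkyl groups, endo selectivity, secured by Lewis-acid complexation, and one enantioface, secured by the catalyst; any E enol ether isomer of 4 carries an inside methyl and should react far more slowly, so it is not carried through.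

Step 4
Reactants: 6 2-[(1R,4R,6S)-6-acetyl-4-methyl-3-(triisopropylsilyloxy)cyclohex-2-en-1-yl]ethyl acetate
Product: 7 2-[4-acetyl-2-methyl-1-(triisopropylsilyloxy)bicyclo[4.1.0]heptan-5-yl]ethyl acetate (acetyl, methyl and side chain all cis; cyclopropane CH2 on the opposite face)
Conditions: Et2Zn, CH2I2, CH2Cl2, 0 °C → rt
Reagents that add atoms: diiodomethane, ICI
Why: Simmons–Smith cyclopropanation (Et2Zn/CH2I2 variant) is selective for the electron-rich silyl enol ether and adds the future C5′; the two new centres (CH2 expected anti to the three cis substituents) are erased in step 6.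

Step 5
Reactants: 7 siloxycyclopropane methyl ketone
Product: 8 2-[4-acetoxy-2-methyl-1-(triisopropylsilyloxy)bicyclo[4.1.0]heptan-5-yl]ethyl acetate (configuration as in 7)
Conditions: mCPBA, NaHCO3, CH2Cl2, 0 °C → rt
Reagents that add atoms: 3-chloroperoxybenzoic acid, OOC(=O)c1cccc(Cl)c1
Why: Baeyer–Villiger oxidation of the methyl ketone, in which the secondary ring carbon migrates in preference to methyl and with retention, turns C8′–acetyl into C8′–OAc cis to the side chain; no alkene is left to be epoxidised at this stage.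

Step 6
Reactants: 8 siloxycyclopropane diacetate
Product: 10 2-[(1R,2S,4R)-2-acetoxy-4-methyl-5-oxocyclohept-6-en-1-yl]ethyl acetate, via chloro ketone 9 (not isolated)
Conditions: FeCl3, DMF, 0 °C → rt; then Et3N, CH2Cl2, rt
Reagents that add atoms: none
Why: Iron trichloride oxidises the siloxycyclopropane to an alkoxy radical whose β-scission cleaves the internal C1′–C6′ bond (the known ring expansion of 1-siloxybicyclo[4.1.0]heptanes to 3-chlorocycloheptanones), and mild base then eliminates HCl to the cyclohept-2-enone, so that C5′ ends up inserted between C1′ and C6′.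

Step 7
Reactants: 10 2-[(1R,2S,4R)-2-acetoxy-4-methyl-5-oxocyclohept-6-en-1-yl]ethyl acetate
Product: 12 (4S,5S,7R)-5-acetoxy-4-(2-acetoxyethyl)-7-methylcyclohept-1-en-1-yl trifluoromethanesulfonate, via lithium enolate 11 (not isolated)
Conditions: LiBH(s-Bu)3 (L-Selectride), THF, −78 °C; then PhNTf2, −78 → 0 °C
Reagents that add atoms: N-phenylbis(trifluoromethanesulfonimide), O=S(=O)(N(c1ccccc1)S(=O)(=O)C(F)(F)F)C(F)(F)F
Why: Conjugate hydride addition to the enone, whose β-carbon C6′ carries only hydrogen, should give the C1′(O)=C5′ enolate regiospecifically, and O-triflation fixes the double bond where ring D needs it (reductive enol triflate formation), with the acetates spared at −78 °C.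

Step 8
Reactants: 12 enol triflate; 13 2-ethenyl-2-methyl-1,3-dioxolane
Product: 15 2-[(1S,2S,4R)-2-acetoxy-4-methyl-5-[2-(2-methyl-1,3-dioxolan-2-yl)ethyl]cyclohept-5-en-1-yl]ethyl acetate, via alkylborane 14 (not isolated)
Conditions: 13, 9-BBN-H, THF, 0 °C → rt; then 12, PdCl2(dppf) (5 mol %), K3PO4 (aq), DMF, 50 °C
Reagents that add atoms: none
Why: Anti-Markovnikov hydroboration gives the primary alkylborane, which should undergo B-alkyl Suzuki–Miyaura coupling with the enol triflate without moving the C1′=C5′ double bond and so installs the masked 3-oxobutyl chain.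

Step 9
Reactants: 15 coupled diacetate
Product: 16 (1S,2S,6R)-2-(2-hydroxyethyl)-6-methyl-5-[2-(2-methyl-1,3-dioxolan-2-yl)ethyl]cyclohept-4-en-1-ol
Conditions: K2CO3, MeOH, rt
Reagents that add atoms: none
Why: Base-catalysed methanolysis (transesterification) removes both acetates and leaves the ketal, the alkene and the stereocentres untouched.

Step 10
Reactants: 16 diol
Product: 17 (3aS,7R,8aS)-7-methyl-6-[2-(2-methyl-1,3-dioxolan-2-yl)ethyl]-3,3a,4,7,8,8a-hexahydro-2H-cyclohepta[b]furan-2-one
Conditions: TEMPO (20 mol %), PhI(OAc)2 (2.5 equiv), CH2Cl2, rt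
Reagents that add atoms: none
Why: The oxoammonium oxidises the primary alcohol selectively to the aldehyde, which closes to the lactol with the cis C8′ hydroxyl and is oxidised on to the cis-fused γ-lactone (oxidative lactonisation of a 1,4-diol).

Step 11
Reactants: 17 cis-fused lactone
Product: 19 (3R,3aS,7R,8aS)-3-[(dimethylamino)methyl]-7-methyl-6-[2-(2-methyl-1,3-dioxolan-2-yl)ethyl]-3,3a,4,7,8,8a-hexahydro-2H-cyclohepta[b]furan-2-one, via lactone enolate 18 (not isolated)
Conditions: LiN(i-Pr)2, THF, −78 °C; then CH2=NMe2+ I−, −78 °C → rt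
Reagents that add atoms: N,N-dimethylmethylideneammonium iodide (Eschenmoser's salt), C=[N+](C)C.[I-]
Why: Mannich aminomethylation of the lactone enolate, expected on the convex face; the new C11′ centre is removed in step 12, and only the lactone can be enolised because the side-chain ketone is still a ketal.

Step 12
Reactants: 19 Mannich base
Product: 21 (3aS,7R,8aS)-7-methyl-3-methylidene-6-[2-(2-methyl-1,3-dioxolan-2-yl)ethyl]-3,3a,4,7,8,8a-hexahydro-2H-cyclohepta[b]furan-2-one, via ammonium iodide 20 (not isolated)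
Conditions: MeI, MeOH, rt; then NaHCO3 (aq), CH2Cl2, rt
Reagents that add atoms: none
Why: Quaternisation followed by base-induced β-elimination of trimethylamine (E1cB) gives the α-methylene lactone.

Step 13
Reactants: 21 methylene lactone ketal
Product: 22 (3aS,7R,8aS)-7-methyl-3-methylidene-6-(3-oxobutyl)-3,3a,4,7,8,8a-hexahydro-2H-cyclohepta[b]furan-2-one
Conditions: PPTS, acetone/H2O, 45 °C
Reagents that add atoms: water, O
Why: Mild acid-catalysed ketal hydrolysis frees the methyl ketone without hydrating the methylene lactone or shifting the ring alkene.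

Step 14
Reactants: 22 synthetic methylene lactone; 23 8-epi-xanthatin
Product: 24 spiro cycloadduct (C1=C2 alkene, 3-acetyl with 3-H cis to 5-H, no oxygen at C1; other centres as in 26)
Conditions: 22 (3 equiv), BHT, toluene (1 M), 90 °C, dark
Reagents that add atoms: none
Why: Thermal intermolecular Diels–Alder reaction of the s-cis dienone C5=C1–C2=C3 of 23 with the methylene lactone of 22 (in excess to outrun self-dimerisation of 23), in which the spiro centre C11′ should arise by addition to the convex face of 22 (cis to 7′-H) with the lactone carbonyl exo, as is usual for α-methylene-γ-butyrolactones, and C5 by attack on the diene face away from the C7–C8–C9 fold of ring B.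

Step 15
Reactants: 24 spiro cycloadduct
Product: 26 target CNP0195550.2, via hydroperoxide 25 (not isolated)
Conditions: O2 (1 atm), DBU (0.2 equiv), CH2Cl2, 0 °C; then PPh3, 0 °C
Reagents that add atoms: dioxygen, O=O
Why: DBU removes the doubly activated 3-H, the dienolate captures O2 at its γ-carbon C1 (base-mediated γ-autoxidation of a β,γ-unsaturated ketone), expected by axial attack anti to the pseudo-axial 5-H so that the trans B/C fusion results, and PPh3 reduces the tertiary hydroperoxide, which has no α-hydrogen and cannot fragment to a ketone.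

Compound list

1 | pent-1-en-3-one | C=CC(=O)CC | starting material
2 | but-3-en-1-yl acetate | CC(=O)OCCC=C | starting material
3 | (3E)-5-oxohept-3-en-1-yl acetate | CCC(=O)/C=C/CCOC(C)=O | intermediate
4 | (3E,5Z)-5-(triisopropylsilyloxy)hepta-3,5-dien-1-yl acetate | C/C=C(O[Si](C(C)C)(C(C)C)C(C)C)/C=C/CCOC(C)=O | intermediate
5 | but-3-en-2-one | CC(=O)C=C | starting material
6 | 2-[(1R,4R,6S)-6-acetyl-4-methyl-3-(triisopropylsilyloxy)cyclohex-2-en-1-yl]ethyl acetate | CC(=O)[C@H]1C[C@@H](C)C(O[Si](C(C)C)(C(C)C)C(C)C)=C[C@H]1CCOC(C)=O | intermediate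
7 | 2-[4-acetyl-2-methyl-1-(triisopropylsilyloxy)bicyclo[4.1.0]heptan-5-yl]ethyl acetate, substituents all cis, cyclopropane CH2 anti | CC(=O)[C@H]1C[C@@H](C)[C@]2(O[Si](C(C)C)(C(C)C)C(C)C)C[C@@H]2[C@H]1CCOC(C)=O | intermediate
8 | 2-[4-acetoxy-2-methyl-1-(triisopropylsilyloxy)bicyclo[4.1.0]heptan-5-yl]ethyl acetate, configuration as in 7 | CC(=O)O[C@H]1C[C@@H](C)[C@]2(O[Si](C(C)C)(C(C)C)C(C)C)C[C@@H]2[C@H]1CCOC(C)=O | intermediate
9 | 2-[2-acetoxy-7-chloro-4-methyl-5-oxocycloheptyl]ethyl acetate (C7′, C8′, C10′ as in 8; chloride drawn trans to the side chain, both epimers converge) | CC(=O)O[C@H]1C[C@@H](C)C(=O)C[C@H](Cl)[C@H]1CCOC(C)=O | intermediate (not isolated)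
10 | 2-[(1R,2S,4R)-2-acetoxy-4-methyl-5-oxocyclohept-6-en-1-yl]ethyl acetate | CC(=O)O[C@H]1C[C@@H](C)C(=O)C=C[C@H]1CCOC(C)=O | intermediate
11 | lithium enolate of the 6,7-dihydro ketone derived from 10 (C1′(OLi)=C5′) | CC(=O)O[C@H]1C[C@@H](C)C([O-])=CC[C@H]1CCOC(C)=O.[Li+] | intermediate (not isolated)
12 | (4S,5S,7R)-5-acetoxy-4-(2-acetoxyethyl)-7-methylcyclohept-1-en-1-yl trifluoromethanesulfonate | CC(=O)O[C@H]1C[C@@H](C)C(OS(=O)(=O)C(F)(F)F)=CC[C@H]1CCOC(C)=O | intermediate
13 | 2-ethenyl-2-methyl-1,3-dioxolane | C=CC1(C)OCCO1 | starting material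
14 | 9-[2-(2-methyl-1,3-dioxolan-2-yl)ethyl]-9-borabicyclo[3.3.1]nonane | CC1(CCB2C3CCCC2CCC3)OCCO1 | intermediate (not isolated)
15 | 2-[(1S,2S,4R)-2-acetoxy-4-methyl-5-[2-(2-methyl-1,3-dioxolan-2-yl)ethyl]cyclohept-5-en-1-yl]ethyl acetate | CC(=O)O[C@H]1C[C@@H](C)C(CCC2(C)OCCO2)=CC[C@H]1CCOC(C)=O | intermediate
16 | (1S,2S,6R)-2-(2-hydroxyethyl)-6-methyl-5-[2-(2-methyl-1,3-dioxolan-2-yl)ethyl]cyclohept-4-en-1-ol | O[C@H]1C[C@@H](C)C(CCC2(C)OCCO2)=CC[C@H]1CCO | intermediate
17 | (3aS,7R,8aS)-7-methyl-6-[2-(2-methyl-1,3-dioxolan-2-yl)ethyl]-3,3a,4,7,8,8a-hexahydro-2H-cyclohepta[b]furan-2-one | C1C(=O)O[C@H]2C[C@@H](C)C(CCC3(C)OCCO3)=CC[C@@H]12 | intermediate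
18 | lithium enolate of lactone 17 | C1=C([O-])O[C@H]2C[C@@H](C)C(CCC3(C)OCCO3)=CC[C@@H]12.[Li+] | intermediate (not isolated)
19 | (3R,3aS,7R,8aS)-3-[(dimethylamino)methyl]-7-methyl-6-[2-(2-methyl-1,3-dioxolan-2-yl)ethyl]-3,3a,4,7,8,8a-hexahydro-2H-cyclohepta[b]furan-2-one | CN(C)C[C@@H]1C(=O)O[C@H]2C[C@@H](C)C(CCC3(C)OCCO3)=CC[C@@H]12 | intermediate
20 | trimethylammonium iodide of 19 (N-methylated Mannich base) | C[N+](C)(C)C[C@@H]1C(=O)O[C@H]2C[C@@H](C)C(CCC3(C)OCCO3)=CC[C@@H]12.[I-] | intermediate (not isolated)
21 | (3aS,7R,8aS)-7-methyl-3-methylidene-6-[2-(2-methyl-1,3-dioxolan-2-yl)ethyl]-3,3a,4,7,8,8a-hexahydro-2H-cyclohepta[b]furan-2-one | C=C1C(=O)O[C@H]2C[C@@H](C)C(CCC3(C)OCCO3)=CC[C@@H]12 | intermediate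
22 | (3aS,7R,8aS)-7-methyl-3-methylidene-6-(3-oxobutyl)-3,3a,4,7,8,8a-hexahydro-2H-cyclohepta[b]furan-2-one (antipode of 2,3-dihydro-8-epi-xanthatin) | C=C1C(=O)O[C@H]2C[C@@H](C)C(CCC(C)=O)=CC[C@@H]12 | intermediate
23 | 8-epi-xanthatin, (3aR,7S,8aR)-7-methyl-3-methylidene-6-[(1E)-3-oxobut-1-en-1-yl]-3,3a,4,7,8,8a-hexahydro-2H-cyclohepta[b]furan-2-one | C=C1C(=O)O[C@@H]2C[C@H](C)C(/C=C/C(C)=O)=CC[C@H]12 | starting material
24 | spiro Diels–Alder adduct of 22 and 23 (C1=C2, 3-H cis to 5-H, acetyl on C3; C5, C7, C8, C10, C11′, C7′, C8′, C10′ as in 26) | C=C1C(=O)O[C@@H]2C[C@H](C)C3=C[C@H](C(C)=O)[C@]4(C[C@@H]3C[C@H]12)C(=O)O[C@H]1C[C@@H](C)C(CCC(C)=O)=CC[C@H]14 | intermediate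
25 | 1-hydroperoxide of the target skeleton (OOH in place of OH at C1) | C=C1C(=O)O[C@@H]2C[C@H](C)[C@@]3(OO)C=C(C(C)=O)[C@]4(C[C@@H]3C[C@H]12)C(=O)O[C@H]1C[C@@H](C)C(CCC(C)=O)=CC[C@H]14 | intermediate (not isolated)
26 | CNP0195550.2, 1-hydroxy-2-en-4-one spiro dimer (1S,5S,7R,8R,10S,11′R,7′S,8′S,10′R) | C=C1C(=O)O[C@@H]2C[C@H](C)[C@@]3(O)C=C(C(C)=O)[C@]4(C[C@@H]3C[C@H]12)C(=O)O[C@H]1C[C@@H](C)C(CCC(C)=O)=CC[C@H]14 | target

Total step count: 15
Longest linear sequence: 15 steps (1/2 → 26; 5, 13 and 23 enter as purchased partners)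

Steps most likely to fail

Step 14. What may go wrong: 23 is diene and dienophile at once, so its self-cycloaddition competes with the cross reaction, and approach to the other diene face or an endo orientation of the lactone carbonyl would give diastereomeric adducts. Fallback, setting out from 23 and coming back to the route at 24: the methylene lactone of 23 is masked by conjugate addition of dimethylamine (Me2NH, THF, 0 °C), which should give the amine adduct 13-(dimethylamino)-11,13-dihydro-8-epi-xanthatin F1, a compound that can act only as the diene. Cycloaddition of F1 with 22 (1.2 equiv, toluene, 90 °C) then gives the aminomethyl cycloadduct F2 without any self-dimer. Quaternisation with MeI to the ammonium iodide F3 and elimination with aqueous NaHCO3 restore the methylene lactone and deliver 24.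

Step 15. What may go wrong: capture of O2 on the other face of the dienolate, which would give the cis ring fusion at C1/C5, or slow base-induced side reactions at the methylene lactone. Fallback, setting out from 24 and coming back at 25: if the hydroperoxide formed is the C1 epimer, 1-epi-hydroperoxide F4, it is not reduced at once. Allylic hydroperoxides epimerise through reversible loss and recapture of O2 at the allylperoxyl radical (Schenck-type radical chain; di-tert-butyl hyponitrite, O2, benzene, 40 °C). This replaces kinetic by thermodynamic control and is expected to favour the trans-fused hydroperoxide 25, which is then reduced with PPh3 as in step 15.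

Step 3. What may go wrong: open-chain Mukaiyama–Michael addition or protodesilylation of 4 under the strongly acidic catalyst, or insufficient endo or enantiofacial control with the hindered 1,4-disubstituted diene. Fallback, setting out from 4 and coming back at 6: auxiliary control replaces catalyst control. The acryloyl imide (4R)-4-benzyl-3-(prop-2-enoyl)-1,3-oxazolidin-2-one F5 is made from commercial (4R)-4-benzyl-1,3-oxazolidin-2-one, n-BuLi and acryloyl chloride. It reacts with 4 under Et2AlCl chelation (CH2Cl2, −78 °C), where the benzyl group blocks one face of the s-cis acryloyl unit, so the endo imide cycloadduct F6 is expected with the same configuration at C7′, C8′ and C10′. LiSEt (THF, 0 °C) displaces the auxiliary to give the S-ethyl thioester F7. Fukuyama coupling of F7 with MeZnI and PdCl2(PPh3)2 (toluene, rt) gives methyl ketone 6 without touching the acetate or the silyl enol ether.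

Further compounds

F1 | step 14 | 13-(dimethylamino)-11,13-dihydro-8-epi-xanthatin (11-H cis to 7-H) | CN(C)C[C@@H]1C(=O)O[C@@H]2C[C@H](C)C(/C=C/C(C)=O)=CC[C@H]12
F2 | step 14 | cycloadduct of F1 and 22 (as 24, with CH–CH2NMe2 in place of C=CH2 at C11) | CN(C)C[C@@H]1C(=O)O[C@@H]2C[C@H](C)C3=C[C@H](C(C)=O)[C@]4(C[C@@H]3C[C@H]12)C(=O)O[C@H]1C[C@@H](C)C(CCC(C)=O)=CC[C@H]14
F3 | step 14 | trimethylammonium iodide of F2 | C[N+](C)(C)C[C@@H]1C(=O)O[C@@H]2C[C@H](C)C3=C[C@H](C(C)=O)[C@]4(C[C@@H]3C[C@H]12)C(=O)O[C@H]1C[C@@H](C)C(CCC(C)=O)=CC[C@H]14.[I-]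
F4 | step 15 | 1-epi-hydroperoxide (C1 epimer of 25) | C=C1C(=O)O[C@@H]2C[C@H](C)[C@]3(OO)C=C(C(C)=O)[C@]4(C[C@@H]3C[C@H]12)C(=O)O[C@H]1C[C@@H](C)C(CCC(C)=O)=CC[C@H]14
F5 | step 3 | (4R)-4-benzyl-3-(prop-2-enoyl)-1,3-oxazolidin-2-one | C=CC(=O)N1[C@H](Cc2ccccc2)COC1=O
F6 | step 3 | imide cycloadduct (as 6, with the N-acyl oxazolidinone in place of acetyl) | O=C([C@H]1C[C@@H](C)C(O[Si](C(C)C)(C(C)C)C(C)C)=C[C@H]1CCOC(C)=O)N1[C@H](Cc2ccccc2)COC1=O
F7 | step 3 | S-ethyl thioester (as 6, with C(=O)SEt in place of acetyl) | CCSC(=O)[C@H]1C[C@@H](C)C(O[Si](C(C)C)(C(C)C)C(C)C)=C[C@H]1CCOC(C)=O
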